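**Retrosynthetic overview**
1. DMGF is a head-to-tail dimer of one monomer (7-O-methylapigenin): C6 of ring A of unit 1 is bonded to C8'' of ring A of unit 2. This hindered biaryl bond is the only strategic disconnection and is cut last, between two complete flavones.
2. Enabling feature: the hydroxyl on C5 of ring A, chelated to the C4 carbonyl of ring C, works as a switch. Free, it sends electrophilic iodine to its ortho carbon C6; O-benzylated, it leaves C8 (between the methoxy-bearing C7 and the ring oxygen O1) as the reactive site. One flavone therefore gives both a 6-iodide and an 8-iodide.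
3. The two iodides are united in one pot (borylation of the 8-iodide, then Suzuki–Miyaura coupling with the unprotected 6-iodophenol). This builds the tetra-ortho-substituted axis and the whole biflavone skeleton at once; one hydrogenolysis then frees three phenols.
4. Ring order: rings A and B are bought; ring C of the monomer is closed before the union (Claisen–Schmidt chalcone, then oxidative cyclisation); no ring is formed afterwards.

Key step: step 6

Assumption: the SMILES defines no configuration at the C6–C8'' axis and the molecule has no stereocentre, so the target is made as the racemic (axially unspecified) compound; flavone numbering is used, with double and triple primes for unit 2.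

**Step 1**
Reactants: 1 2',6'-dihydroxy-4'-methoxyacetophenone; 2 4-(benzyloxy)benzaldehyde
Product: 3 (E)-3-[4-(benzyloxy)phenyl]-1-(2,6-dihydroxy-4-methoxyphenyl)prop-2-en-1-one
Conditions: KOH (50% aq.), EtOH, 0 °C to rt; then aq. HCl
Reagents that add atoms: none
Why: Claisen–Schmidt aldol condensation: hydroxide generates the methyl ketone enolate, which adds to the non-enolisable aldehyde, and E1cB loss of water under thermodynamic control gives the conjugated E-enone, the benzyl ether being inert to aqueous base.

**Step 2**
Reactants: 3 (E)-3-[4-(benzyloxy)phenyl]-1-(2,6-dihydroxy-4-methoxyphenyl)prop-2-en-1-one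
Product: 5 2-[4-(benzyloxy)phenyl]-5-hydroxy-7-methoxy-4H-chromen-4-one (4'-O-benzylgenkwanin), via flavanone 4 (not isolated)
Conditions: I2 (10 mol %), DMSO, 130 °C
Reagents that add atoms: none
Why: Iodine-catalysed oxidative cyclisation in DMSO: 6-endo oxa-Michael addition of one ortho hydroxyl closes ring C to flavanone 4, α-iodination and loss of HI then give the chromone while DMSO reoxidises HI to I2, and the second ortho hydroxyl remains as the chelated 5-OH.

**Step 3**
Reactants: 5 2-[4-(benzyloxy)phenyl]-5-hydroxy-7-methoxy-4H-chromen-4-one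
Product: 6 2-[4-(benzyloxy)phenyl]-5-hydroxy-6-iodo-7-methoxy-4H-chromen-4-one
Conditions: NIS (1.0 equiv), DMF, 0 °C to rt, dark
Reagents that add atoms: N-iodosuccinimide, O=C1CCC(=O)N1I
Why: Electrophilic aromatic iodination (SEAr) by NIS under neutral conditions: in 5-hydroxy-7-alkoxyflavones the free chelated 5-OH makes its ortho carbon C6 the most nucleophilic position of ring A, a regiochemistry with close precedent for this flavone class, and one equivalent of reagent in the dark limits 6,8-di-iodination.

**Step 4**
Reactants: 5 2-[4-(benzyloxy)phenyl]-5-hydroxy-7-methoxy-4H-chromen-4-one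
Product: 7 5-(benzyloxy)-2-[4-(benzyloxy)phenyl]-7-methoxy-4H-chromen-4-one
Conditions: BnBr, K2CO3, n-Bu4NI (cat.), DMF, 70 °C
Reagents that add atoms: benzyl bromide, BrCc1ccccc1
Why: Williamson ether synthesis: warm K2CO3 in DMF overcomes the hydrogen bond of the chelated 5-OH and the phenoxide is O-benzylated, which removes the ortho-directing phenol and so switches the next iodination from C6 to C8.

**Step 5**
Reactants: 7 5-(benzyloxy)-2-[4-(benzyloxy)phenyl]-7-methoxy-4H-chromen-4-one
Product: 8 5-(benzyloxy)-2-[4-(benzyloxy)phenyl]-8-iodo-7-methoxy-4H-chromen-4-one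
Conditions: NIS (1.1 equiv), CF3CO2H (cat.), MeCN, 0 °C to rt
Reagents that add atoms: N-iodosuccinimide, O=C1CCC(=O)N1I
Why: Acid-activated SEAr iodination: once O5 is alkylated, 5,7-dialkoxyflavones are iodinated at C8, which lies between the methoxy-bearing C7 and the ring oxygen O1 and para to the 5-alkoxy group and is less hindered than C6 between two freely rotating alkoxy groups, while ring B and the benzyl rings are too electron-poor to compete.

**Step 6**
Reactants: 8 5-(benzyloxy)-2-[4-(benzyloxy)phenyl]-8-iodo-7-methoxy-4H-chromen-4-one; 6 2-[4-(benzyloxy)phenyl]-5-hydroxy-6-iodo-7-methoxy-4H-chromen-4-one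
Product: 10 5''-(benzyloxy)-2,2''-bis[4-(benzyloxy)phenyl]-5-hydroxy-7,7''-dimethoxy-[6,8''-bi-4H-chromene]-4,4''-dione (4',4''',5''-tri-O-benzyl-DMGF; racemic about the axis), via flavone-8-boronic pinacol ester 9 (not isolated)
Conditions: 8 (1.2 equiv), pinacolborane, Et3N, PdCl2(MeCN)2 (4 mol %), SPhos (8 mol %), 1,4-dioxane, 80 °C; then 6, K3PO4 (3 M aq.), 100 °C
Reagents that add atoms: none
Why: One-pot borylation/Suzuki–Miyaura cross-coupling: SPhos-ligated zerovalent palladium inserts into the C8–iodine bond of 8 and the arylpalladium iodide is borylated by pinacolborane/Et3N to give 9; after addition of 6 and aqueous K3PO4 the same catalyst inserts into the C6–iodine bond of 6, the borate of 9 transmetalates and reductive elimination from divalent palladium forms the C6–C8'' bond. The closest known reaction types are the one-pot borylation/Suzuki–Miyaura synthesis of tetra-ortho-substituted biaryls with dialkylbiarylphosphine ligands and the Suzuki–Miyaura union of iodoflavones with flavone-8-boronates. No ring is closed and no stereocentre is set: the new axis, flanked by the 5-hydroxyl, the two methoxy groups and the ring oxygen of unit 2, forms as a racemate, which is all the target requires. The step needs 6,8''-regiochemistry and cross- rather than homo-coupling; the first is fixed by the positions of the two iodine atoms (C6 in 6, C8 in 8), the second by converting 8 completely into 9 before 6 is added. The bulky, electron-rich ligand is chosen so that transmetalation and reductive elimination at the doubly ortho-oxygenated centres outrun protodeboronation, and the chelated 5-hydroxyl of 6 needs no protection because its phenoxide survives the base and can bind boron to bring the two partners together at palladium.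

**Step 7**
Reactants: 10 5''-(benzyloxy)-2,2''-bis[4-(benzyloxy)phenyl]-5-hydroxy-7,7''-dimethoxy-[6,8''-bi-4H-chromene]-4,4''-dione
Product: 11 DMGF (7,7''-di-O-methylagathisflavone; 5,5''-dihydroxy-2,2''-bis(4-hydroxyphenyl)-7,7''-dimethoxy-[6,8''-bi-4H-chromene]-4,4''-dione)
Conditions: H2 (1 atm), 10% Pd/C, THF–MeOH, rt
Reagents that add atoms: none
Why: Heterogeneous hydrogenolysis of the three benzyl aryl ethers: the neutral conditions leave the two methyl ethers and the chromone C2=C3 bonds untouched and avoid the acid that could reopen ring C of a 5-hydroxy-8-arylflavone and reclose it as the 6-aryl isomer (Wessely–Moser rearrangement).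

**Compound list**
1 | 2',6'-dihydroxy-4'-methoxyacetophenone | CC(=O)c1c(O)cc(OC)cc1O | starting material
2 | 4-(benzyloxy)benzaldehyde | O=Cc1ccc(OCc2ccccc2)cc1 | starting material
3 | (E)-3-[4-(benzyloxy)phenyl]-1-(2,6-dihydroxy-4-methoxyphenyl)prop-2-en-1-one | COc1cc(O)c(C(=O)/C=C/c2ccc(OCc3ccccc3)cc2)c(O)c1 | intermediate
4 | racemic 2-[4-(benzyloxy)phenyl]-5-hydroxy-7-methoxychroman-4-one (flavanone, not isolated) | COc1cc(O)c2c(c1)OC(c1ccc(OCc3ccccc3)cc1)CC2=O | intermediate
5 | 2-[4-(benzyloxy)phenyl]-5-hydroxy-7-methoxy-4H-chromen-4-one (4'-O-benzylgenkwanin) | COc1cc(O)c2c(=O)cc(-c3ccc(OCc4ccccc4)cc3)oc2c1 | intermediate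
6 | 2-[4-(benzyloxy)phenyl]-5-hydroxy-6-iodo-7-methoxy-4H-chromen-4-one | COc1cc2oc(-c3ccc(OCc4ccccc4)cc3)cc(=O)c2c(O)c1I | intermediate
7 | 5-(benzyloxy)-2-[4-(benzyloxy)phenyl]-7-methoxy-4H-chromen-4-one | COc1cc(OCc2ccccc2)c2c(=O)cc(-c3ccc(OCc4ccccc4)cc3)oc2c1 | intermediate
8 | 5-(benzyloxy)-2-[4-(benzyloxy)phenyl]-8-iodo-7-methoxy-4H-chromen-4-one | COc1cc(OCc2ccccc2)c2c(=O)cc(-c3ccc(OCc4ccccc4)cc3)oc2c1I | intermediate
9 | 5-(benzyloxy)-2-[4-(benzyloxy)phenyl]-7-methoxy-8-(4,4,5,5-tetramethyl-1,3,2-dioxaborolan-2-yl)-4H-chromen-4-one (not isolated) | COc1cc(OCc2ccccc2)c2c(=O)cc(-c3ccc(OCc4ccccc4)cc3)oc2c1B1OC(C)(C)C(C)(C)O1 | intermediate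
10 | 5''-(benzyloxy)-2,2''-bis[4-(benzyloxy)phenyl]-5-hydroxy-7,7''-dimethoxy-[6,8''-bi-4H-chromene]-4,4''-dione (racemic about the axis) | COc1cc2oc(-c3ccc(OCc4ccccc4)cc3)cc(=O)c2c(O)c1-c1c(OC)cc(OCc2ccccc2)c2c(=O)cc(-c3ccc(OCc4ccccc4)cc3)oc12 | intermediate
11 | DMGF (7,7''-di-O-methylagathisflavone, racemic about the axis) | COc1cc2oc(-c3ccc(O)cc3)cc(=O)c2c(O)c1-c1c(OC)cc(O)c2c(=O)cc(-c3ccc(O)cc3)oc12 | target

**Step count and risks**
Total step count: 7. Longest linear sequence: 6 steps (steps 1, 2, 4, 5, 6, 7).

Steps most likely to fail: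

1. Step 6. The doubly ortho-oxygenated boronate may protodeboronate, and the iodide may be reduced during borylation. Transmetalation at the tetra-ortho-substituted centre may be slow, and oxidative addition at the phenoxide-bearing iodide may be retarded, so that homocoupling takes over. The fallback is a Negishi coupling with a protected phenol; it sets out from 6 and 8 and comes back to the route at 11. Compound 6 is O-benzylated (BnBr, K2CO3, DMF, 60 °C) to 5-(benzyloxy)-2-[4-(benzyloxy)phenyl]-6-iodo-7-methoxy-4H-chromen-4-one F1. Compound 8 is converted by direct zinc insertion (Zn dust, LiCl, THF, 50 °C) into [5-(benzyloxy)-2-[4-(benzyloxy)phenyl]-7-methoxy-4-oxo-4H-chromen-8-yl]zinc iodide F2, a water-free nucleophile that cannot protodeboronate. Coupling of the two (Pd2(dba)3, RuPhos, THF–NMP, 70 °C) should give 5,5''-bis(benzyloxy)-2,2''-bis[4-(benzyloxy)phenyl]-7,7''-dimethoxy-[6,8''-bi-4H-chromene]-4,4''-dione F3. Hydrogenolysis of its four benzyl ethers under the conditions of step 7 leads to 11.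

2. Step 1. The doubly deprotonated ketone enolises and adds slowly, so Cannizzaro disproportionation of the aldehyde and incomplete conversion may dominate; early ring closure to the flavanone would be harmless. The fallback is a Baker–Venkataraman-type acylation route; it sets out from 1 and comes back at 5, bypassing 3, 4 and step 2. The polyanion of 1 (LiN(SiMe3)2, 4 equiv, THF, −78 °C) is C-acylated with 4-(benzyloxy)benzoyl chloride to give 1-[4-(benzyloxy)phenyl]-3-(2,6-dihydroxy-4-methoxyphenyl)propane-1,3-dione F4. Acid-catalysed cyclodehydration (AcOH, cat. H2SO4, 90 °C) then closes ring C to 5.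

3. Step 7. The chromone C2=C3 bonds may be over-reduced, or cleavage of the hindered 5''-O-benzyl ether may stall through poor solubility and catalyst poisoning by traces of iodide. The fallback is a Lewis-acid debenzylation; it sets out from 10 and comes back at 11. BCl3 with pentamethylbenzene in CH2Cl2 at −78 °C should cleave the three benzyl ethers, the scavenger trapping the benzyl cations, while the non-chelated methyl ethers are not touched at this temperature. No new compound is made on this way (entry F0).

**Further compounds**
F1 | step 6 | 5-(benzyloxy)-2-[4-(benzyloxy)phenyl]-6-iodo-7-methoxy-4H-chromen-4-one | COc1cc2oc(-c3ccc(OCc4ccccc4)cc3)cc(=O)c2c(OCc2ccccc2)c1I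
F2 | step 6 | [5-(benzyloxy)-2-[4-(benzyloxy)phenyl]-7-methoxy-4-oxo-4H-chromen-8-yl]zinc iodide | COc1cc(OCc2ccccc2)c2c(=O)cc(-c3ccc(OCc4ccccc4)cc3)oc2c1[Zn]I
F3 | step 6 | 5,5''-bis(benzyloxy)-2,2''-bis[4-(benzyloxy)phenyl]-7,7''-dimethoxy-[6,8''-bi-4H-chromene]-4,4''-dione (racemic about the axis) | COc1cc2oc(-c3ccc(OCc4ccccc4)cc3)cc(=O)c2c(OCc2ccccc2)c1-c1c(OC)cc(OCc2ccccc2)c2c(=O)cc(-c3ccc(OCc4ccccc4)cc3)oc12
F4 | step 1 | 1-[4-(benzyloxy)phenyl]-3-(2,6-dihydroxy-4-methoxyphenyl)propane-1,3-dione | COc1cc(O)c(C(=O)CC(=O)c2ccc(OCc3ccccc3)cc2)c(O)c1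
F0 | step 7 | none | none
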